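The numbers in the tables were generated by integration from invented constants; scatter was added.

At the first reading, 0.417 min after mixing, the north run already lacked 26.2% of its charge: monomer in chains and free monomer did not add up to the whole. At its last reading, 5.00 min, the gap stood at 27.7%, and [protic impurity] over [free monomer] charged was 27.6% in that run. In the north-west run the first gap was 7.40% against a charge ratio of 7.20%. So I read one free monomer lost for each protic impurity, early in the run, with the impurity as limiting reagent of that loss.

| flask | free monomer | protic impurity | initiator | remark | time |
|---|---|---|---|---|---|
| north-west | 0.25 M | 0.018 M | 5.8 mM | run made earlier |  |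
| west | 0.25 M | 0.035 M | 5.8 mM | run made earlier |  |
| north | 0.25 M | 0.069 M | 5.8 mM | run made earlier |  |
| summer | 0.25 M | 0.0750 M | 5.8 mM |  | 10 min |
| autumn | 0.25 M | 0.0200 M | 5.8 mM |  | 10 min |

| run | time / min | monomer in chains / % | free monomer / % |
|---|---|---|---|
| north-west | 0.417 | 35.9 | 56.7 |
| north-west | 1.33 | 57.8 | 35.7 |
| north-west | 2.50 | 65.9 | 26.9 |
| north-west | 4.00 | 69.7 | 23.7 |
| north-west | 5.00 | 70.2 | 20.7 |
| west | 0.417 | 32.4 | 53.1 |
| west | 1.33 | 54.1 | 31.9 |
| west | 2.50 | 61.2 | 25.2 |
| west | 4.00 | 64.8 | 20.7 |
| west | 5.00 | 67.3 | 19.4 |
| north | 0.417 | 28.4 | 45.4 |
| north | 0.833 | 40.1 | 32.7 |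
| north | 1.33 | 45.2 | 26.4 |
| north | 2.50 | 52.6 | 19.5 |
| north | 5.00 | 57.9 | 14.4 |

(standard deviation of a reading: 0.5 percentage points)

* which of the two ends with the longer chains by the average number of monomer units in a chain (chains begun, living or dead) ("neither" if they lie within 10%) (summer / autumn / neither)
* average number of monomer units in a chain (chains begun, living or dead) at the end, summer
* average number of monomer units in a chain (chains begun, living or dead) at the end, autumn

- the average divides the monomer in chains by the number of chains begun, living and dead together
- the earlier runs do not show the number of chains; that part of a forecast is a guess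

I had to choose which recipe to charge next. Summer has 0.175 M and autumn 0.230 M of what I called the chain budget: [free monomer] charged minus [protic impurity] charged. At 5.00 min, the share of the budget in chains read 77.2% in the north-west run and 80.1% in the north run, although the impurity differed. The runs do not show the number of chains, but both recipes hold 5.8 mM of initiator, so I guessed the same number in each. The lengths should then stand as the budgets, a ratio of 1.31, which clears the margin of 10%. I committed to autumn. Taking one chain per initiator and the north-west share, which was read at 5.00 min although the recipes run to 10 min, my own reckoning gave 23.3 for summer and 30.6 for autumn.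

The forecast also named autumn, with 24.5 for summer and 32 for autumn, each a little above mine. One of its grounds was that “each impurity molecule instantly removes one monomer”.

The flask gave autumn, with 25.3 for summer and 31.9 for autumn.

    free monomer + initiator → living end + monomer in chains (k = 0.350 L mol⁻¹ s⁻¹)
    free monomer + living end → monomer in chains + living end, rate k2*[living end]*[free monomer] (k = 12.0 L mol⁻¹ s⁻¹)
    2 living end → dead end (k = 28.0 L mol⁻¹ s⁻¹)
    protic impurity + free monomer → quenched substrate (k = 0.830 L mol⁻¹ s⁻¹)

In autumn at 0.467 min, the half-life of protic impurity by its step with free monomer was 0.10 min, shorter than the 0.82 min half-life of free monomer by the step that adds it to living ends, by a factor of 7.97. At 10.0 min, autumn's monomer in chains and free monomer together made 92.0% of the charge, and its chain budget was 92.0%. The neighbour flask, like autumn but with 0.050 M of protic impurity, had a budget of 0.200 M, which scaled autumn's length to 27.7, and it ended at 28.3.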